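Target that leaves the flask reappears as side product, as I read these runs, so the sum of the two counts what has been fed in so far. While target stands flat, its share of that sum (the selectivity) is the standing target over the feed to date, so what I watch is how many times the standing target has been replaced.

| flask | solid substrate | temperature | remark | time |
|---|---|---|---|---|
| dusk | 2.1 M | 90 °C | run made earlier |  |
| dawn | 2.1 M | 112 °C | run made earlier |  |
| south | 1.5 M | 120 °C |  | 8.0 min |
| north | 1.5 M | 100 °C |  | 8.0 min |
| south-west | 1.5 M | 80 °C |  | 8.0 min |

| run | time / min | target / % | side product / % | solid substrate / % |
|---|---|---|---|---|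
| dusk | 2.00 | 7.3 | 0.8 | 85.8 |
| dusk | 6.00 | 14.0 | 16.4 | 60.0 |
| dusk | 12.0 | 13.5 | 50.0 | 26.0 |
| dusk | 20.0 | 7.8 | 89.3 | 0 |
| dusk | 25.0 | 3.2 | 95.1 | 0 |
| dawn | 0.500 | 3.6 | 0.3 | 95.2 |
| dawn | 1.50 | 6.9 | 3.7 | 88.6 |
| dawn | 3.00 | 8.3 | 13.4 | 77.2 |
| dawn | 5.00 | 7.7 | 28.3 | 63.2 |
| dawn | 6.00 | 8.1 | 36.4 | 53.4 |

(scatter of a reading: 0.5 percentage points)

- as a solid, counted per litre of solution: solid substrate
- at the start none of the solid substrate is in solution
- what has only dissolved of solid substrate counts as not reacted

- the flask that comes out highest in share of target in all that became target or side product, or "all alike" when all lie within 1.5 percentage points (south / north / south-west / all alike)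
- share of target in all that became target or side product, south
- share of target in all that became target or side product, north
- share of target in all that became target or side product, south-west

Dusk and dawn look nearly the same at 6.00 min: the charge is equal, and dusk has used 40.0 % of its solid substrate and dawn 46.6 %. Yet the share is 46.1 % in dusk and 18.2 % in dawn. Between 6.00 min and 12.0 min of dusk, target stands near flat and I read 2.46 min as the turnover time of target: the standing target divided by the rate at which side product grows. Dawn between 3.00 min and 6.00 min reads 1.07 min. Because dusk's target turns over more slowly than dawn's, dusk has counted 2.44 turnovers by that time and dawn 5.61, and the share is about the inverse of the count.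

I take the logarithm of the turnover time as straight in temperature and assume the charge does not shift it. That gives 0.791 min for south, 1.68 min for north and 3.58 min for south-west. Over 8.0 min my shares are 9.89 %, 21.0 % and 44.8 %, and south and south-west lie outside the temperatures read. The forecast, on a side-product rate that “fits second order in target better than first”, names south-west with 11 %, 22 % and 58 %. We share the order, and its south-west stands higher than mine.

The flasks give 9.72 % in south, 20.5 % in north and 57.2 % in south-west, so south-west comes highest and the forecast held.

    starting material ⇌ target + by-product (K = 0.702 M, k = 0.00551 s⁻¹, Ea = 111 kJ mol⁻¹, ΔH = 29.0 kJ mol⁻¹)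
    solid substrate ⇌ starting material, rate k2*(cs2 - [starting material]) while solid is left; crystals form when [starting material] > cs2 (solubility = 0.860 M, k = 0.00324 s⁻¹)
    target + by-product → side product (k = 0.0116 M⁻¹ s⁻¹, Ea = 78.0 kJ mol⁻¹)
    (constants at 80 °C)

In north at 8.00 min, by-product has a half-life of 1.1 min against its turning with target into side product, and with [by-product] at 0.226 M and [target] at 0.226 M that is a turnover time of 1.53 min beside my 1.68 min, drawn from the 2.46 min of dusk and the 1.07 min of dawn, while at 3.93 min target is made 1.06 times as fast as it is used up, the near balance of a resting state. The repeat of north at 75 °C I do not read as an inverse count: side product ends at 7.50 % against target at 19.3 %, so the target there has been replaced less than once, and the share stands at 72.0 %.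

All runs are calculated on assumed constants; the scatter is artificial.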